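The vessel took its free monomer as a steady feed over 2.0 h onto transfer agent and initiator, and I had to say what stood in it after 5.0 d.

| setting | spring | autumn | dawn | flask |
|---|---|---|---|---|
| free monomer | 0.40 M (fed, over 2.0 h) | 0.40 M (fed, over 2.0 h) | 0.40 M (fed, over 2.0 h) | 0.40 M (fed, over 2.0 h) |
| transfer agent | 0.040 M | 0.040 M | 0.060 M | 0.0400 M |
| initiator | 0.13 mol% | 0.3 mol% | 0.2 mol% | 0.2 mol% |
| remark | run made earlier; the fed solution adds 0.25 times the starting volume | run made earlier; the fed solution adds 0.25 times the starting volume | run made earlier; the fed solution adds 0.25 times the starting volume | the fed solution adds 0.25 times the starting volume |
| time |  |  |  | 5.0 d |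

- spring (time / d: monomer in chains / %, free monomer / %): 0.333: 13, 88; 0.833: 23, 76; 1.67: 30, 69; 4.00: 33, 68
- autumn (time / d: monomer in chains / %, free monomer / %): 0.333: 29, 69; 0.833: 49, 51; 1.67: 58, 43; 4.00: 60, 41
- dawn (time / d: monomer in chains / %, free monomer / %): 0.500: 23, 76; 1.25: 31, 69; 2.50: 33, 68; 4.00: 36, 69

(readings scatter by 1.5 percentage points)

- every charge counts on the volume at the start, and the solution that is fed holds the whole dose
- the average divides the monomer in chains by the number of chains begun, living and dead together
- the earlier runs do not show the number of chains; that part of a forecast is a guess

- average number of monomer units in a chain (chains begun, living or dead) at 5.0 d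
- part of the free monomer that has reacted at 5.0 d

A rate is a constant times what is present, so I read the free monomer that stopped falling in the earlier runs, with some remaining, as a sign that its active partner had stopped being there. I took that partner to be a living end, made from initiator and lost on transfer agent. The autumn run, with more initiator than the spring run, stopped at 41% free monomer against 68%. The dawn run, with more initiator and more transfer agent than the spring run, stopped at 69%.

So I let the logarithm of the fraction of free monomer left grow with initiator over transfer agent. Scaled to this flask's recipe, the autumn reading gave 0.594 and the spring reading 0.593, which puts the reacted fraction at 44.8%.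

The runs show no chains, so what followed was my guess. The readings stopped, so I took the transfer agent to end chains and begin none. Its charge stood at 50.0 times the initiator, so I expected few of its molecules to be used. That gave me one quantity, the units per initiator (the kinetic chain length), meaning the reacted fraction of free monomer divided by the initiator's fraction of it: 224.

The forecast gave 46% reacted, close to my figure, but 4.6 units per chain, far from mine, and said “This assumes all the agent starts chains”.

The flask gave 45.6% reacted and 240 units per chain, 52.2 times the forecast's chain and close to my 224, with 98% of the transfer agent left and 0% of the initiator.

    free monomer + initiator → living end + monomer in chains (k = 5.58 /M/h)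
    free monomer + living end → monomer in chains + living end, rate k2*[living end]*[free monomer] (k = 72.8 /M/h)
    living end + transfer agent → dead chain (kL = 2.26 /M/h)
    initiator → spent initiator (k = 0.0403 /h)

In the flask, at the charged amounts, a living end added free monomer 322 times as fast as it met transfer agent, and at 5.0 d still 179 times as fast. For a neighbouring flask, with 1.6 M free monomer, initiator loaded on it and transfer agent held, the scaled reckoning gave 454 units per initiator, and that flask gave 471 units per chain at 91.9% reacted.

The readings stem from a simulated flask with made-up constants.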